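If free catalyst is lost by pairs (second-order decay), its amount summed over time depends on charge and time through their product, and making target and turning target into isomer of the product both run in proportion to free catalyst, so two flasks with equal substrate and dissolved gas should hold the same target at equal product of charge and time.

| setting | Sunday's | Saturday's | flask |
|---|---|---|---|
| substrate | 0.40 M | 0.40 M | 0.40 M |
| gas phase | 200 mM (held) | 200 mM (held) | 200 mM (held) |
| free catalyst | 2.1 mM | 4.2 mM | 2.1 mM |
| remark | the very flask that is asked about, followed so far | run made earlier |  |
| time |  |  | 8.0 d |

Sunday's run (percent of the substrate charged)

| time / h | target / % |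
|---|---|
| 6.00 | 1 |
| 12.0 | 2 |
| 15.0 | 6 |
| 25.0 | 4 |

Saturday's run (percent of the substrate charged)

| time / d | target / % |
|---|---|
| 2.08 | 9 |
| 4.00 | 13 |
| 6.00 | 14 |
| 8.00 | 16 |

(scatter of a reading: 1.5 percentage points)

- the target standing at 8.0 d, as a percentage of the substrate charged
- the change that raises the amount of target at 8.0 d, in percent of the substrate charged most ("none" if none brings more than 2 percentage points) (autumn / dusk / noon / none)
- amount of target at 8.0 d, in percent of the substrate charged, after autumn

- autumn: doubling the amount of free catalyst, all else as stated
- dusk: doubling the transfer coefficient of the gas phase, all else as stated
- noon: doubling the saturation concentration of gas phase, all else as stated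

- at the start none of the gas is dissolved
- what may be going on: gas phase <-> dissolved gas; substrate + dissolved gas + free catalyst -> free catalyst + target; 2 free catalyst -> spent catalyst; target + free catalyst <-> isomer of the product + free catalyst

The flask, charged like Sunday's and read at 8.0 d, thus meets Saturday's flask at 4.00 d, its equivalent time, the time at which Saturday's flask has had the same product of charge and time. Saturday's flask reads 13% there, give or take 1.5 percentage points, and this estimate leans low, because the gas enters by time and the flask has had twice as long to fill. Autumn is Saturday's recipe, so its estimate is the reading of 16%, a step of 3 points. Noon doubles the gas term in the making step, a gain of the order of the 13% already read, which is more than autumn's step. Dusk shortens the filling but leaves the level to which the dissolved gas fills.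

The forecast gives 12.3%, 16% after autumn, and noon as the best change, holding that “Total turnover is limited by catalyst death, so more catalyst helps only logarithmically.”

The flask gives 14.3%, 15.6% after autumn, and noon as the best change, with a gain of 8 points against 1.3 points for autumn and 1.3 points for dusk.

    gas phase ⇌ dissolved gas, rate k1*(csat - [dissolved gas]) (kL = 9.81 × 10⁻⁴ min⁻¹)
    substrate + dissolved gas + free catalyst → free catalyst + target (k = 0.584 M⁻² min⁻¹)
    2 free catalyst → spent catalyst (k = 0.185 M⁻¹ min⁻¹)
    target + free catalyst ⇌ isomer of the product + free catalyst, rate k4*[free catalyst]*[target] forward; the back reaction follows from the equilibrium constant (K = 2.30, k = 1.63 M⁻¹ min⁻¹)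

Dissolved gas approaches saturation with a time constant of 0.708 d, shorter than the 0.894 d first half-life of free catalyst in this flask but longer than the 0.447 d in Saturday's flask. At equal equivalent time this flask holds 14.3% against Saturday's reading of 13%, give or take 1.5 points, and the same flask read at 3.0 d, with an equivalent time of 1.50 d, short of Saturday's first reading at 2.08 d, holds 9.54% against that reading's 9%.

The readings were generated by integration with constants of no real substance; scatter was added.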